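The 17‑membered lactam ring is numbered N1 (lactam nitrogen), C2 (carbonyl), C3, C4 (stereocentre), N5. C4 carries an undecyl chain, the tertiary N‑methylamine N5 and the C3–C2 arm attached to N1. This is the pattern of an aldehyde–amine–alkyne coupling whose alkyne is an N‑tosyl ynamide, a latent form of the lactam. One copper‑catalysed operation joins dodecanal to both ends of an open chain, forming C4–N5 and C3–C4, closing the ring and setting 4R. The chain carries a secondary N‑methylamine at one end and a terminal N‑tosyl ynamide at the other, both released by a single fluoride treatment. Hydration and N–S cleavage then give the target.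

Key step: step 7

Remark on numbering: the macrocycles are named with the working numbering N1, C2, C3, C4, N5, N9, N14. The lowest‑locant name of the target is (8R)‑1,9,13‑trimethyl‑8‑undecyl‑1,5,9,13‑tetraazacycloheptadecan‑6‑one.

Remark on the ligand: the sense of induction of CuBr/Quinap with an ynamide nucleophile is extrapolated from simple alkynes. (S)‑Quinap is written, and its antipode is to be used should an acyclic model reaction show the opposite sense.

Remark on the chain: its two ends are introduced already differentiated, one as a fluoride‑labile carbamate of the N‑methylamine and one as the sulfonamide. No symmetrical tetraamine has to be desymmetrised, the amine stays capped during the copper N‑alkynylation, and no acid is needed once the ynamide exists.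

Step 1
Reactants: 1 3‑chloro‑N‑methylpropan‑1‑amine hydrochloride
Product: 2 2‑(trimethylsilyl)ethyl (3‑chloropropyl)(methyl)carbamate
Conditions: Teoc‑OSu (1.05 equiv), Et3N (2.2 equiv), CH2Cl2, 0 °C to rt
Reagents that add atoms: N‑[2‑(trimethylsilyl)ethoxycarbonyloxy]succinimide (Teoc‑OSu), C[Si](C)(C)CCOC(=O)ON1C(=O)CCC1=O
Why: Carbamate formation by N‑acylation of the liberated secondary amine with an active carbonate is much faster at 0 °C than self‑alkylation of the chloroamine.

Step 2
Reactants: 2 2‑(trimethylsilyl)ethyl (3‑chloropropyl)(methyl)carbamate; 3 N,N'‑dimethylbutane‑1,4‑diamine (5 equiv)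
Product: 4 2‑(trimethylsilyl)ethyl methyl[3‑[methyl[4‑(methylamino)butyl]amino]propyl]carbamate
Conditions: KI (0.2 equiv), K2CO3 (1.5 equiv), MeCN, 60 °C; excess 3 washed out with water
Reagents that add atoms: none
Why: SN2 N‑alkylation with iodide‑catalysed halide exchange (Finkelstein type) on a symmetrical secondary diamine held in large excess should stop at mono‑alkylation, and the carbamate is inert to amines.

Step 3
Reactants: 5 3‑bromopropan‑1‑amine hydrobromide
Product: 6 N‑(3‑bromopropyl)‑4‑methylbenzenesulfonamide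
Conditions: TsCl (1.0 equiv), Et3N (2.1 equiv), CH2Cl2, 0 °C
Reagents that add atoms: 4‑methylbenzenesulfonyl chloride (TsCl), Cc1ccc(cc1)S(=O)(=O)Cl
Why: N‑sulfonylation of a primary amine is fast at 0 °C, where the neutral bromoalkyl sulfonamide does not close to the azetidine.

Step 4
Reactants: 4 2‑(trimethylsilyl)ethyl methyl[3‑[methyl[4‑(methylamino)butyl]amino]propyl]carbamate; 6 N‑(3‑bromopropyl)‑4‑methylbenzenesulfonamide
Product: 7 2‑(trimethylsilyl)ethyl methyl[3‑[methyl[4‑[methyl[3‑(4‑methylbenzenesulfonamido)propyl]amino]butyl]amino]propyl]carbamate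
Conditions: iPr2NEt (1.5 equiv), MeCN, 50 °C
Reagents that add atoms: none
Why: SN2 N‑alkylation of the remaining secondary amine by a primary bromide; with only a hindered amine base in MeCN the sulfonamide N–H stays un‑ionised, so neither azetidine closure nor sulfonamide alkylation should compete.

Step 5
Reactants: 7 2‑(trimethylsilyl)ethyl methyl[3‑[methyl[4‑[methyl[3‑(4‑methylbenzenesulfonamido)propyl]amino]butyl]amino]propyl]carbamate; 8 (bromoethynyl)triisopropylsilane
Product: 9 2‑(trimethylsilyl)ethyl methyl[3‑[methyl[4‑[methyl[3‑[N‑[(triisopropylsilyl)ethynyl]‑4‑methylbenzenesulfonamido]propyl]amino]butyl]amino]propyl]carbamate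
Conditions: CuSO4·5H2O (0.2 equiv), 1,10‑phenanthroline (0.4 equiv), K3PO4 (2 equiv), 8 (1.3 equiv), toluene, 70 °C
Reagents that add atoms: none
Why: Copper‑catalysed N‑alkynylation of a secondary sulfonamide with a bromoalkyne (amidative cross‑coupling) is standard for N‑alkyl tosylamides; the sulfonamide is the only N–H in 7, and phenanthroline binds copper more firmly than the chain amines.

Step 6
Reactants: 9 2‑(trimethylsilyl)ethyl methyl[3‑[methyl[4‑[methyl[3‑[N‑[(triisopropylsilyl)ethynyl]‑4‑methylbenzenesulfonamido]propyl]amino]butyl]amino]propyl]carbamate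
Product: 11 N‑ethynyl‑4‑methyl‑N‑[3‑[methyl[4‑[methyl[3‑(methylamino)propyl]amino]butyl]amino]propyl]benzenesulfonamide, via carbamate‑protected terminal ynamide 10 (not isolated)
Conditions: TBAF (4 equiv), THF, 0 °C to rt; cold aq. K2CO3 work‑up, basic alumina, used at once
Reagents that add atoms: none
Why: Fluoride cleaves the alkynyl C–Si bond first (protodesilylation) and then triggers β‑elimination of the 2‑(trimethylsilyl)ethyl carbamate with loss of ethene and CO2, both under non‑acidic conditions that a terminal N‑sulfonyl ynamide tolerates.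

Step 7
Reactants: 11 N‑ethynyl‑4‑methyl‑N‑[3‑[methyl[4‑[methyl[3‑(methylamino)propyl]amino]butyl]amino]propyl]benzenesulfonamide; 12 dodecanal
Product: 14 (4R)‑5,9,14‑trimethyl‑1‑(4‑methylphenylsulfonyl)‑4‑undecyl‑1,5,9,14‑tetraazacycloheptadec‑2‑yne, via iminium ion 13 (not isolated)
Conditions: CuBr (0.2 equiv), (S)‑Quinap (0.22 equiv), 4 Å MS, toluene, Ar, 25 °C; 11 added over 20 h to 12 (1.3 equiv) and catalyst, final 2 mM
Reagents that add atoms: none
Why: Proposed new method: dodecanal and the secondary N‑methylamine end of 11 condense to the iminium ion 13 (the sieves take up the water) while CuBr/(S)‑Quinap turns the terminal ynamide C–H into a copper acetylide, whose carbon C3 adds to the iminium carbon C4, so that C4–N5 and C3–C4 are made in one operation. The closest known reactions are the CuBr/Quinap‑catalysed enantioselective three‑component coupling of aldehydes, secondary amines and terminal alkynes, copper acetylide additions of terminal ynamides to iminium‑type electrophiles, and non‑asymmetric ring‑closing aldehyde–amine–alkyne couplings; new is an ynamide as the alkyne partner in an enantioselective, ring‑closing version. The 17‑membered ring closes by C3–C4 bond formation as a 17‑endo‑trig attack on the iminium (C4 and N5 both become ring atoms), and a ring of this size takes up the linear N1–C2≡C3–C4 unit without strain. C4 is set by the chiral P,N‑ligand on monovalent copper, which exposes one face of the iminium to the bound acetylide (ligand enantiomer chosen for 4R), and the open chain has no stereocentre that could oppose it. The step needs ring closure to win over chain‑to‑chain coupling and the addition to occur inside the ligand pocket: slow addition of 11 to a 2 mM solution should secure the first, and the chelating P,N‑ligand, which holds copper more firmly than the isolated tertiary amines of the chain, the second. The N‑tosyl group keeps N1 non‑basic, so only the N‑methylamine end forms the iminium and only the ynamide C–H is metalated.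

Step 8
Reactants: 14 (4R)‑5,9,14‑trimethyl‑1‑(4‑methylphenylsulfonyl)‑4‑undecyl‑1,5,9,14‑tetraazacycloheptadec‑2‑yne
Product: 16 (4R)‑5,9,14‑trimethyl‑1‑(4‑methylphenylsulfonyl)‑4‑undecyl‑1,5,9,14‑tetraazacycloheptadecan‑2‑one, via keteniminium ion 15 (not isolated)
Conditions: TsOH·H2O (4.5 equiv), MeCN/H2O (10:1), 0 °C to rt; cold aq. K2CO3 work‑up, extracted at once
Reagents that add atoms: water, O
Why: Brønsted‑acid hydration of an ynamide: protonation at C3 gives the keteniminium, water adds at C2 and tautomerisation gives the N‑sulfonyl amide with the carbonyl at C2 and CH2 at C3, while C4 is not involved and keeps its configuration.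

Step 9
Reactants: 16 (4R)‑5,9,14‑trimethyl‑1‑(4‑methylphenylsulfonyl)‑4‑undecyl‑1,5,9,14‑tetraazacycloheptadecan‑2‑one
Product: 17 (4R)‑5,9,14‑trimethyl‑4‑undecyl‑1,5,9,14‑tetraazacycloheptadecan‑2‑one
Conditions: SmI2 (3 equiv), THF, −78 °C; sat. NH4Cl, then pH 11, CH2Cl2 extraction
Reagents that add atoms: none
Why: Reductive desulfonylation: single‑electron transfer from divalent samarium to the N‑acyl sulfonamide cleaves the weak N–S bond at low temperature, and the amide, the tertiary amines and C4 are left untouched.

Compound list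
1 | 3‑chloro‑N‑methylpropan‑1‑amine hydrochloride | CNCCCCl.Cl | starting material
2 | 2‑(trimethylsilyl)ethyl (3‑chloropropyl)(methyl)carbamate | CN(CCCCl)C(=O)OCC[Si](C)(C)C | intermediate
3 | N,N'‑dimethylbutane‑1,4‑diamine | CNCCCCNC | starting material
4 | 2‑(trimethylsilyl)ethyl methyl[3‑[methyl[4‑(methylamino)butyl]amino]propyl]carbamate | CNCCCCN(C)CCCN(C)C(=O)OCC[Si](C)(C)C | intermediate
5 | 3‑bromopropan‑1‑amine hydrobromide | NCCCBr.Br | starting material
6 | N‑(3‑bromopropyl)‑4‑methylbenzenesulfonamide | Cc1ccc(cc1)S(=O)(=O)NCCCBr | intermediate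
7 | 2‑(trimethylsilyl)ethyl methyl[3‑[methyl[4‑[methyl[3‑(4‑methylbenzenesulfonamido)propyl]amino]butyl]amino]propyl]carbamate | Cc1ccc(cc1)S(=O)(=O)NCCCN(C)CCCCN(C)CCCN(C)C(=O)OCC[Si](C)(C)C | intermediate
8 | (bromoethynyl)triisopropylsilane | CC(C)[Si](C#CBr)(C(C)C)C(C)C | starting material
9 | 2‑(trimethylsilyl)ethyl methyl[3‑[methyl[4‑[methyl[3‑[N‑[(triisopropylsilyl)ethynyl]‑4‑methylbenzenesulfonamido]propyl]amino]butyl]amino]propyl]carbamate | CC(C)[Si](C#CN(CCCN(C)CCCCN(C)CCCN(C)C(=O)OCC[Si](C)(C)C)S(=O)(=O)c1ccc(C)cc1)(C(C)C)C(C)C | intermediate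
10 | 2‑(trimethylsilyl)ethyl [3‑[[4‑[[3‑(N‑ethynyl‑4‑methylbenzenesulfonamido)propyl](methyl)amino]butyl](methyl)amino]propyl](methyl)carbamate | C#CN(CCCN(C)CCCCN(C)CCCN(C)C(=O)OCC[Si](C)(C)C)S(=O)(=O)c1ccc(C)cc1 | intermediate (not isolated)
11 | N‑ethynyl‑4‑methyl‑N‑[3‑[methyl[4‑[methyl[3‑(methylamino)propyl]amino]butyl]amino]propyl]benzenesulfonamide | CNCCCN(C)CCCCN(C)CCCN(C#C)S(=O)(=O)c1ccc(C)cc1 | intermediate
12 | dodecanal | CCCCCCCCCCCC=O | starting material
13 | N‑methyl‑N‑[3‑[methyl[4‑[methyl[3‑(N‑ethynyl‑4‑methylbenzenesulfonamido)propyl]amino]butyl]amino]propyl]dodecan‑1‑iminium ion | CCCCCCCCCCCC=[N+](C)CCCN(C)CCCCN(C)CCCN(C#C)S(=O)(=O)c1ccc(C)cc1 | intermediate (not isolated)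
14 | (4R)‑5,9,14‑trimethyl‑1‑(4‑methylphenylsulfonyl)‑4‑undecyl‑1,5,9,14‑tetraazacycloheptadec‑2‑yne | CCCCCCCCCCC[C@@H]1C#CN(S(=O)(=O)c2ccc(C)cc2)CCCN(C)CCCCN(C)CCCN1C | intermediate
15 | (4R)‑5,9,14‑trimethyl‑1‑(4‑methylphenylsulfonyl)‑4‑undecyl‑1,5,9,14‑tetraazacycloheptadeca‑1,2‑dien‑1‑ium (N1=C2=C3 keteniminium ion) | CCCCCCCCCCC[C@@H]1C=C=[N+](S(=O)(=O)c2ccc(C)cc2)CCCN(C)CCCCN(C)CCCN1C | intermediate (not isolated)
16 | (4R)‑5,9,14‑trimethyl‑1‑(4‑methylphenylsulfonyl)‑4‑undecyl‑1,5,9,14‑tetraazacycloheptadecan‑2‑one | CCCCCCCCCCC[C@@H]1CC(=O)N(S(=O)(=O)c2ccc(C)cc2)CCCN(C)CCCCN(C)CCCN1C | intermediate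
17 | (4R)‑5,9,14‑trimethyl‑4‑undecyl‑1,5,9,14‑tetraazacycloheptadecan‑2‑one | CCCCCCCCCCC[C@@H]1CC(=O)NCCCN(C)CCCCN(C)CCCN1C | target

Total step count: 9.
Longest linear sequence: 8 steps (steps 1, 2, 4, 5, 6, 7, 8, 9; step 3 is a one‑step branch).

Steps most likely to fail

1. Step 7 (the step that bears the label "Proposed new method:").
- What may go wrong: chain‑to‑chain coupling may outrun ring closure. Copper may move from the chiral ligand to the 1,3‑diamine unit of the chain, so that the acetylide adds with poor facial selectivity. The amine may also add to the copper‑activated ynamide.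
- Fallback with known reactions, in which stereocentre and ring are made in separate events; it sets out from 7 and comes back at 14.
- TBAF in THF removes the carbamate from 7 to give 4‑methyl‑N‑[3‑[methyl[4‑[methyl[3‑(methylamino)propyl]amino]butyl]amino]propyl]benzenesulfonamide F1.
- F1, dodecanal 12 and ethynyltrimethylsilane are combined in the established intermolecular CuBr/Quinap three‑component coupling (toluene, 4 Å MS, rt). This should give 4‑methyl‑N‑[3‑[methyl[4‑[methyl[3‑[methyl[(3R)‑1‑(trimethylsilyl)tetradec‑1‑yn‑3‑yl]amino]propyl]amino]butyl]amino]propyl]benzenesulfonamide F2, with the stereocentre set free of any ring‑closure constraint.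
- NBS with catalytic AgNO3 in acetone, the amines being held as their trifluoroacetate salts, exchanges silicon for bromine to give N‑[3‑[[4‑[[3‑[[(3R)‑1‑bromotetradec‑1‑yn‑3‑yl](methyl)amino]propyl](methyl)amino]butyl](methyl)amino]propyl]‑4‑methylbenzenesulfonamide F3.
- Intramolecular copper‑catalysed N‑alkynylation of the sulfonamide (CuSO4·5H2O, 1,10‑phenanthroline, K3PO4, toluene, 80 °C, slow addition to 2 mM) is a known way to macrocyclic ynamides. It closes the N1–C2 bond and returns to 14.

2. Step 5.
- What may go wrong: the chain amines may sequester the copper, or the bromoalkyne may be consumed by homocoupling before the sulfonamide is alkynylated.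
- Fallback without copper and without the bromoalkyne; it sets out from 7 and comes back at 10.
- Trichloroethylene and Cs2CO3 in DMF at 50 °C (addition of the sulfonamide to dichloroacetylene formed in the flask) give 2‑(trimethylsilyl)ethyl methyl[3‑[methyl[4‑[methyl[3‑[N‑[(E)‑1,2‑dichloroethenyl]‑4‑methylbenzenesulfonamido]propyl]amino]butyl]amino]propyl]carbamate F4.
- PhLi (2.5 equiv) in THF at −78 °C effects elimination to the chloroynamide and chlorine–lithium exchange. Aqueous quench gives the terminal ynamide 10, here isolated.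
- 10 rejoins the route in the carbamate‑cleaving stage of step 6 (TBAF) to give 11.

3. Step 8.
- What may go wrong: in strong acid the protonated N5 may depart from C4, an ionisation assisted by the ynamide nitrogen, with ring opening or loss of configuration. The β‑amino N‑tosyl lactam may also lose N5 by β‑elimination during basic work‑up.
- Fallback by a two‑stage oxygen transfer under weakly acidic and then neutral conditions; it sets out from 14 and comes back at 16.
- Acetic acid (excess) in toluene at 60–80 °C adds across the ynamide (hydroacyloxylation, known for N‑sulfonyl ynamides). This should give (2E,4R)‑5,9,14‑trimethyl‑1‑(4‑methylphenylsulfonyl)‑4‑undecyl‑1,5,9,14‑tetraazacycloheptadec‑2‑en‑2‑yl acetate F5.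
- n‑Butylamine in CH2Cl2 at rt then takes over the acetyl group (aminolysis of the enol ester, as in ynamide‑mediated amide coupling). The freed enol tautomerises to 16, which is reduced at once as in step 9.

Further compounds
F1 | step 7 | 4‑methyl‑N‑[3‑[methyl[4‑[methyl[3‑(methylamino)propyl]amino]butyl]amino]propyl]benzenesulfonamide | CNCCCN(C)CCCCN(C)CCCNS(=O)(=O)c1ccc(C)cc1
F2 | step 7 | 4‑methyl‑N‑[3‑[methyl[4‑[methyl[3‑[methyl[(3R)‑1‑(trimethylsilyl)tetradec‑1‑yn‑3‑yl]amino]propyl]amino]butyl]amino]propyl]benzenesulfonamide | CCCCCCCCCCC[C@H](C#C[Si](C)(C)C)N(C)CCCN(C)CCCCN(C)CCCNS(=O)(=O)c1ccc(C)cc1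
F3 | step 7 | N‑[3‑[[4‑[[3‑[[(3R)‑1‑bromotetradec‑1‑yn‑3‑yl](methyl)amino]propyl](methyl)amino]butyl](methyl)amino]propyl]‑4‑methylbenzenesulfonamide | CCCCCCCCCCC[C@H](C#CBr)N(C)CCCN(C)CCCCN(C)CCCNS(=O)(=O)c1ccc(C)cc1
F4 | step 5 | 2‑(trimethylsilyl)ethyl methyl[3‑[methyl[4‑[methyl[3‑[N‑[(E)‑1,2‑dichloroethenyl]‑4‑methylbenzenesulfonamido]propyl]amino]butyl]amino]propyl]carbamate | Cl/C=C(/Cl)N(CCCN(C)CCCCN(C)CCCN(C)C(=O)OCC[Si](C)(C)C)S(=O)(=O)c1ccc(C)cc1
F5 | step 8 | (2E,4R)‑5,9,14‑trimethyl‑1‑(4‑methylphenylsulfonyl)‑4‑undecyl‑1,5,9,14‑tetraazacycloheptadec‑2‑en‑2‑yl acetate | CCCCCCCCCCC[C@@H]1/C=C(/OC(C)=O)N(S(=O)(=O)c2ccc(C)cc2)CCCN(C)CCCCN(C)CCCN1C
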